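**Assumption:** (2S,2'S)-2,2'-bioxirane, the diepoxide made from natural L-tartaric acid, is taken as a purchasable starting material.

## Retrosynthetic overview

1. The C1' carbinol comes from the corresponding C5 ketone by Felkin–Anh hydride reduction, so C5 controls C1'.
2. The C5–C1' bond comes from a visible-light photoredox/HAT/nickel C(sp3)–H acylation of the 2,3-cis tetrahydrofuran laurate with dec-9-enoic acid, trans to the ring substituents.
3. The laurate is put on the ring alcohol before the coupling and carried to the end, so no protecting groups are used.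
4. The tetrahydrofuran, the only ring, is formed second, by sulfoxonium ylide homologation and 5-exo-tet closure of a terminal epoxy alcohol.
5. The epoxy alcohol comes from mono-opening of (S,S)-diepoxybutane with a butyl Grignard reagent; its two stereocentres become C2 and C3.

## Route

**Step 1**
Reactants: 1 (2S,2'S)-2,2'-bioxirane; 2 n-butylmagnesium chloride
Product: 3 (1S)-1-[(2S)-oxiran-2-yl]hexan-1-ol
Conditions: n-BuMgCl (1.0 equiv), CuI (10 mol %), 1 (2.0 equiv), THF, −40 °C; aq NH4Cl
Reagents that add atoms: none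
Why: Copper-catalysed SN2 Grignard opening at one terminal CH2 of the C2-symmetric diepoxide touches neither stereocentre, and the excess of 1 suppresses double opening.

**Step 2**
Reactants: 3 (1S)-1-[(2S)-oxiran-2-yl]hexan-1-ol
Product: 5 (2S,3S)-2-pentyltetrahydrofuran-3-ol, via sulfoxonium betaine 4 (not isolated)
Conditions: Me3S(O)I (3 equiv), NaH (3 equiv), DMSO, 25 to 80 °C
Reagents that add atoms: trimethylsulfoxonium iodide, C[S+](C)(C)=O.[I-]
Why: Dimethylsulfoxonium methylide opens the terminal epoxide at CH2 and the hexanol alkoxide displaces DMSO in a 5-exo-tet closure (ylide-mediated epoxy alcohol to hydroxytetrahydrofuran homologation), so both stereocentres are retained and the threo diol becomes the 2,3-cis ring.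

**Step 3**
Reactants: 5 (2S,3S)-2-pentyltetrahydrofuran-3-ol; 6 dodecanoyl chloride
Product: 7 (2S,3S)-2-pentyltetrahydrofuran-3-yl dodecanoate
Conditions: 6 (1.2 equiv), pyridine, DMAP (cat.), CH2Cl2, 0 to 25 °C
Reagents that add atoms: none
Why: DMAP-catalysed O-acylation of the secondary alcohol proceeds with retention and installs the final laurate, which also shields the upper ring face and deactivates C2–H and C3–H for the next step.

**Step 4**
Reactants: 7 (2S,3S)-2-pentyltetrahydrofuran-3-yl dodecanoate; 8 dec-9-enoic acid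
Product: 10 (2S,3S,5R)-5-(dec-9-enoyl)-2-pentyltetrahydrofuran-3-yl dodecanoate, via tert-butyl dec-9-enoyl carbonate 9 (not isolated)
Conditions: 8 (2.0 equiv), Boc2O (2.5 equiv), Ir[dF(CF3)ppy]2(dtbbpy)PF6 (2 mol %), NiBr2(dme) (10 mol %), dtbbpy (12 mol %), quinuclidine (20 mol %), MeCN, 450 nm LEDs, 25 °C
Reagents that add atoms: none
Why: Proposed new method: the excited trivalent iridium photocatalyst oxidises quinuclidine to its radical cation, which abstracts the most hydridic and least hindered α-oxy hydrogen at C5 (C2–H is tertiary, flanked by pentyl and inductively deactivated by the neighbouring acyloxy group; C3–H, the allylic, the α-carbonyl and the chain C–H bonds are polarity-mismatched), while zerovalent nickel/dtbbpy inserts into mixed anhydride 9 to give an acyl divalent nickel species that captures the C5 radical on the face opposite the cis pentyl and laurate groups and reductively eliminates from trivalent nickel, setting C5 (R) in the 2,5-trans sense, with the released tert-butyl carbonate taking up the proton from quinuclidinium; the closest known reactions are photoredox/quinuclidine-HAT/nickel α-oxy C(sp3)–H arylation and alkylation of simple cyclic ethers and nickel/photoredox acylation of alkyl radicals with anhydride-activated carboxylic acids, neither shown as a site- and diastereoselective C–H acylation of a 2,3-disubstituted tetrahydrofuran used as the limiting partner.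

**Step 5**
Reactants: 10 (2S,3S,5R)-5-(dec-9-enoyl)-2-pentyltetrahydrofuran-3-yl dodecanoate
Product: 11 (2S,3S,5R)-5-[(1R)-1-hydroxydec-9-en-1-yl]-2-pentyltetrahydrofuran-3-yl dodecanoate
Conditions: LiBH(s-Bu)3 (1.1 equiv), THF, −78 °C; aq NH4Cl
Reagents that add atoms: none
Why: Felkin–Anh (polar model) hydride delivery by the bulky borohydride anti to the ring C5–O bond gives the threo (1R) carbinol under control of C5, and at −78 °C the ketone is reduced much faster than the laurate ester while the terminal alkene is inert.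

## Compound list

1 | (2S,2'S)-2,2'-bioxirane [(S,S)-1,2:3,4-diepoxybutane] | C1O[C@@H]1[C@@H]1CO1 | starting material
2 | n-butylmagnesium chloride | CCCC[Mg]Cl | starting material
3 | (1S)-1-[(2S)-oxiran-2-yl]hexan-1-ol | CCCCC[C@H](O)[C@@H]1CO1 | intermediate
4 | dimethyl[(3S,4S)-3-hydroxy-4-oxidononyl]sulfoxonium (betaine, not isolated) | CCCCC[C@H]([O-])[C@@H](O)CC[S+](C)(C)=O | intermediate
5 | (2S,3S)-2-pentyltetrahydrofuran-3-ol | C1C[C@H](O)[C@H](CCCCC)O1 | intermediate
6 | dodecanoyl chloride | CCCCCCCCCCCC(=O)Cl | starting material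
7 | (2S,3S)-2-pentyltetrahydrofuran-3-yl dodecanoate | C1C[C@H](OC(=O)CCCCCCCCCCC)[C@H](CCCCC)O1 | intermediate
8 | dec-9-enoic acid | C=CCCCCCCCC(=O)O | starting material
9 | tert-butyl dec-9-enoyl carbonate (mixed anhydride, not isolated) | C=CCCCCCCCC(=O)OC(=O)OC(C)(C)C | intermediate
10 | (2S,3S,5R)-5-(dec-9-enoyl)-2-pentyltetrahydrofuran-3-yl dodecanoate | C=CCCCCCCCC(=O)[C@H]1C[C@H](OC(=O)CCCCCCCCCCC)[C@H](CCCCC)O1 | intermediate
11 | (2S,3S,5R)-5-[(1R)-1-hydroxydec-9-en-1-yl]-2-pentyltetrahydrofuran-3-yl dodecanoate | C=CCCCCCCC[C@@H](O)[C@H]1C[C@H](OC(=O)CCCCCCCCCCC)[C@H](CCCCC)O1 | target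

## Step count and risks

Total steps: 5. Longest linear sequence: 5 (1 → 3 → 5 → 7 → 10 → 11).

**Most likely to fail, first: step 4 (the proposed C–H acylation).** The risks are low conversion with 7 as the limiting partner, hydrogen abstraction at C2 or along the chains, and a modest trans:cis ratio at C5.

The fallback uses known chemistry, sets out from 3 and comes back at 10. It fixes the radical site with a carboxyl group instead of relying on C–H selectivity:
- Copper-catalysed opening of 3 with CH2=CHMgBr (CuI cat., THF, −30 °C) gives (4S,5S)-dec-1-ene-4,5-diol F1.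
- Mukaiyama-type aerobic oxidative cyclisation closes the 2,5-trans ring to (2S,3S,5R)-5-(hydroxymethyl)-2-pentyltetrahydrofuran-3-ol F2. Conditions: Co(modp)2 (modp = 1-morpholinocarbamoyl-4,4-dimethyl-1,3-pentanedionate), O2, t-BuOOH cat., i-PrOH, 55 °C.
- TEMPO/PhI(OAc)2 in MeCN–H2O oxidises only the primary alcohol, giving (2R,4S,5S)-4-hydroxy-5-pentyltetrahydrofuran-2-carboxylic acid F3.
- Acylation with 6 (pyridine, DMAP; NaHCO3 work-up) gives (2R,4S,5S)-4-(dodecanoyloxy)-5-pentyltetrahydrofuran-2-carboxylic acid F4.
- Acid 8 is converted with (COCl)2 and catalytic DMF into dec-9-enoyl chloride F5.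
- The established photoredox/nickel decarboxylative acyl coupling of α-oxy acids with acyl chlorides joins F4 and F5 with loss of CO2 to give 10. Conditions: Ir[dF(CF3)ppy]2(dtbbpy)PF6, NiCl2(dme), dtbbpy, DBU, 1,4-dioxane, blue LEDs. The same C5 radical is trapped trans to the ring substituents.

**Second: step 2 (ylide homologation and ring closure).** The risks are Payne-type isomerisation products, oxetane formation and incomplete closure.

The fallback sets out from 3 and comes back at 5. It replaces the one-pot ylide process by formyl-anion homologation and anomeric reduction: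
- 3 is opened at CH2 with 2-lithio-1,3-dithiane (2.2 equiv, THF, −30 to 0 °C) to give (2S,3S)-1-(1,3-dithian-2-yl)octane-2,3-diol F6.
- MeI/CaCO3 in aqueous MeCN unmasks the aldehyde, which closes to the lactol (4S,5S)-5-pentyltetrahydrofuran-2,4-diol F7.
- Et3SiH/BF3·OEt2 (CH2Cl2, −40 °C) removes the anomeric hydroxyl to give 5 without touching either stereocentre.

**Third: step 5 (reduction).** The risks are insufficient threo selectivity or attack on the laurate.

The fallback sets out from 10 and comes back at 11. It uses the opposite, chelation-controlled selectivity and then inverts: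
- Zn(BH4)2 (Et2O, −30 °C) gives the erythro alcohol (2S,3S,5R)-5-[(1S)-1-hydroxydec-9-en-1-yl]-2-pentyltetrahydrofuran-3-yl dodecanoate F8.
- Mitsunobu inversion with chloroacetic acid (PPh3, DIAD, THF) gives (2S,3S,5R)-5-[(1R)-1-(chloroacetoxy)dec-9-en-1-yl]-2-pentyltetrahydrofuran-3-yl dodecanoate F9.
- Thiourea/NaHCO3 in EtOH at 50 °C removes only the chloroacetate, leaving the laurate, to give 11.

## Further compounds

F1 | step 4 | (4S,5S)-dec-1-ene-4,5-diol | CCCCC[C@H](O)[C@@H](O)CC=C
F2 | step 4 | (2S,3S,5R)-5-(hydroxymethyl)-2-pentyltetrahydrofuran-3-ol | OC[C@H]1C[C@H](O)[C@H](CCCCC)O1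
F3 | step 4 | (2R,4S,5S)-4-hydroxy-5-pentyltetrahydrofuran-2-carboxylic acid | OC(=O)[C@H]1C[C@H](O)[C@H](CCCCC)O1
F4 | step 4 | (2R,4S,5S)-4-(dodecanoyloxy)-5-pentyltetrahydrofuran-2-carboxylic acid | OC(=O)[C@H]1C[C@H](OC(=O)CCCCCCCCCCC)[C@H](CCCCC)O1
F5 | step 4 | dec-9-enoyl chloride | C=CCCCCCCCC(=O)Cl
F6 | step 2 | (2S,3S)-1-(1,3-dithian-2-yl)octane-2,3-diol | CCCCC[C@H](O)[C@@H](O)CC1SCCCS1
F7 | step 2 | (4S,5S)-5-pentyltetrahydrofuran-2,4-diol (anomer mixture) | OC1C[C@H](O)[C@H](CCCCC)O1
F8 | step 5 | (2S,3S,5R)-5-[(1S)-1-hydroxydec-9-en-1-yl]-2-pentyltetrahydrofuran-3-yl dodecanoate | C=CCCCCCCC[C@H](O)[C@H]1C[C@H](OC(=O)CCCCCCCCCCC)[C@H](CCCCC)O1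
F9 | step 5 | (2S,3S,5R)-5-[(1R)-1-(chloroacetoxy)dec-9-en-1-yl]-2-pentyltetrahydrofuran-3-yl dodecanoate | C=CCCCCCCC[C@@H](OC(=O)CCl)[C@H]1C[C@H](OC(=O)CCCCCCCCCCC)[C@H](CCCCC)O1
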